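The constants used here belong to no real substance; the flask was simulated.

Follow the reagent through each flask and leave the rest for later.

| flask | starting material | reagent | second substrate | protic impurity | time | remark |
|---|---|---|---|---|---|---|
| autumn | 2.0 mM | 0.500 equiv | 5.00 equiv | 2.00 mM | 15 s | everything together at the start |
| winter | 2.0 mM (fed, over 10 s) | 0.500 equiv | 5.00 equiv | 2.00 mM | 15 s | all else is in the flask from the start; the feed brings no volume worth counting |
| dawn | 2.0 mM | 0.500 equiv | 5.00 equiv (fed, over 10 s) | 2.00 mM | 15 s | all else is in the flask from the start; the feed brings no volume worth counting |

    starting material + reagent → target (k1 = 210 M⁻¹ s⁻¹)
    second substrate + reagent → second product (k2 = 59 M⁻¹ s⁻¹)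
    2 second substrate → self-condensation product (k3 = 4.3 M⁻¹ s⁻¹)
    target → over-reaction product (k4 = 0.038 s⁻¹)
    starting material + protic impurity → quenched substrate (k5 = 38 M⁻¹ s⁻¹)

- a step written with two of one species runs at k times the square of its concentration and takes two of it each time
- run time (autumn): 15 s

- which flask leads in amount of over-reaction product, in percent of the starting material charged ("all alike" within 1.5 percentage points) (autumn / winter / dawn / all alike)
- how much over-reaction product is there at the end, in percent of the starting material charged: autumn
- how much over-reaction product is there at the end, in percent of the starting material charged: winter
- how much over-reaction product is there at the end, in percent of the starting material charged: dawn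

What do you freeze? The standing fractions of the reagent's two partners: a for the starting material and b for the second substrate, each a fraction of its own charge. The reagent is the limiting reagent at 0.500 equiv. In autumn its pseudo-first-order lifetime with both partners at full charge is 0.990 s. That is shorter than the 9.1 s half-life of starting material by quenching, other concentrations as charged, and the 11.6 s first half-life of second substrate by self-condensation, so the freeze is fair.

What goes to target? Take the first-step constant times a, and divide by that term plus the second-step constant times the equivalents of second substrate times b. In autumn, where a and b are whole, this gives 41.6%.

But in winter the starting material is fed, so what is a? It is what the feed brings in one lifetime. Second substrate carries the winter lifetime, 1.69 s, so a is 16.9%, and the first-step term stays the smaller. That makes the reagent's share, the part of the reagent that turns into target while the partners stand frozen, 10.8%.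

And dawn? Mirror it: starting material sets the lifetime at 2.38 s, b is 23.8%, and the share is 74.9%.

How much over-reaction product? Multiply the share by the reagent's equivalents, then let that target decay by the fourth step from one lifetime until the end. I get 8.58% for autumn, 2.14% for winter and 14.3% for dawn.

The forecast also names dawn but stands lower than my figures, at 7.7% for autumn, 1.8% for winter and 13.2% for dawn, holding that “Feeding the second substrate slowly leaves the reagent for the starting material”.

The simulation gives 8.13% for autumn, 1.96% for winter and 13.8% for dawn, so dawn leads, and each value lies under my figure.

Now take the neighbour of winter charged with 2.00 equiv of reagent, everything else held. My reckoning of the share has no term in the reagent's equivalents, so with the partners taken as frozen it carries 10.8% over unchanged. Multiplying by the new equivalents gives 21.6% of the starting material charged as target formed, and the same decay leaves 8.55% as over-reaction product. That neighbour holds 16.4% target and 8.13% over-reaction product after 15.0 s, together 24.5%, which is more than the 21.6% reckoned, and 32.8% of its second substrate is left at that time.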